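**Plan**

- Locants follow spiro[5.5]undecane: C1–C5 are the ring-B carbons (C2 bears Br, C3 bears Me and OH), C6 is the spiro atom, and C7–C11 form ring A (C7(Me)=C8, Br on C10, gem-dimethyl C11).
- Feature used: the bond joining the two fully substituted carbons C6 and C11 has the C10 bromide as its neighbour, and the C3 oxygen stands 1,4 to C6 in ring B. Ring B therefore maps onto a 4-substituted phenol whose ipso carbon can attack a bromonium ion spanning C10/C11.
- Retrosynthesis: cut C2–Br and C3–OH (bromohydrin of a C2=C3 alkene), then C3–CH3 (alkenyl triflate of a ketone), then C6–C11 together with C10–Br (dearomative closure of ring A), then the arene–C7 and C9–C10 bonds of an acyclic aryl diene.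
- Forward: 2-butyn-1-ol, an isobutenyl Grignard reagent and 4-hydroxyphenylboronic acid are joined to the Z-aryl diene 8, so ring B enters as the arene. Ring A closes in step 5; ring B is then taken from dienone to enone, to the methyl-bearing alkene and to the bromohydrin.
- Stereochemistry: the Z-alkene comes from trans-hydroalumination/iodination; C10 from catalyst-controlled bromonium delivery (step 5); C6 from ligand-controlled choice between the two dienone double bonds (step 6); C2 and C3 from anti addition of Br+/water to C2=C3 under the influence of the spiro centre (step 9).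

Key step: step 5

Assumption: the absolute sense of the two catalyst-controlled steps (5 and 6) cannot be derived for this substrate, so the catalyst hand named in step 5 is taken as that giving 10S, and the mirror-image catalyst is used if the first run shows the opposite sense; in step 6 a first run shows which ligand enantiomer delivers 6R.

**Route**

Step 1
Reactants: 1 but-2-yn-1-ol
Product: 3 (2Z)-3-iodobut-2-en-1-ol, via cyclic alkenylalanate 2 (not isolated)
Conditions: Red-Al (1.5 equiv), THF, 0 °C → rt; then I2, THF, −78 → 0 °C
Reagents that add atoms: iodine, II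
Why: Hydroxyl-directed trans-hydroalumination of the propargylic alcohol places aluminium on C3 in a five-membered alanate, and iodinolysis with retention should give the Z-iodoalkene in which iodine is cis to the CH2O arm, the geometry later needed for aryl cis to C9.

Step 2
Reactants: 3 (2Z)-3-iodobut-2-en-1-ol
Product: 4 (2Z)-1-bromo-3-iodobut-2-ene
Conditions: CBr4, PPh3, CH2Cl2, 0 °C
Reagents that add atoms: carbon tetrabromide, BrC(Br)(Br)Br
Why: The Appel reaction converts the primary allylic alcohol into the bromide under neutral conditions, leaving the alkenyl iodide and the alkene geometry untouched.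

Step 3
Reactants: 4 (2Z)-1-bromo-3-iodobut-2-ene; 5 (2-methylprop-1-en-1-yl)magnesium bromide
Product: 6 (2Z)-2-iodo-6-methylhepta-2,5-diene
Conditions: CuI (10 mol %), THF, −40 → 0 °C
Reagents that add atoms: none
Why: Copper-catalysed SN2 coupling of an allylic bromide with an alkenyl Grignard reagent should give the skipped diene, because the SN2′ path would have to attack the carbon that already carries iodine and methyl.

Step 4
Reactants: 6 (2Z)-2-iodo-6-methylhepta-2,5-diene; 7 (4-hydroxyphenyl)boronic acid
Product: 8 4-[(2Z)-6-methylhepta-2,5-dien-2-yl]phenol
Conditions: Pd(dppf)Cl2 (3 mol %), K2CO3, THF/H2O, 50 °C; aq NH4Cl work-up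
Reagents that add atoms: none
Why: Suzuki–Miyaura coupling of an alkenyl iodide proceeds with retention of the alkene geometry and tolerates the unprotected phenol, so no protecting group is needed.

Step 5
Reactants: 8 4-[(2Z)-6-methylhepta-2,5-dien-2-yl]phenol
Product: 9 (10S)-10-bromo-7,11,11-trimethylspiro[5.5]undeca-1,4,7-trien-3-one
Conditions: NBS (1.05 equiv), (R)-BINOL-derived thiophosphoramide Lewis base (10 mol %), toluene/CH2Cl2 2:1, −78 °C, dark
Reagents that add atoms: N-bromosuccinimide, O=C1CCC(=O)N1Br
Why: Proposed new method: the chiral Lewis base takes Br+ from NBS and passes it to one face of the electron-rich, unhindered C10=C11 alkene; the bromonium ion is opened at tertiary C11, anti to bromine, by the arene ipso carbon para to the hydroxyl, and the hydroxy-arenium ion loses its O–H proton to succinimide anion to give the cross-conjugated dienone. The closest known reaction types are catalytic enantioselective bromonium-initiated polyene cyclisation terminated by an arene and electrophile-triggered ipso-cyclisation of para-oxygenated arenes to spirodienones. Ring A closes in a 6-endo-trig mode with respect to the activated alkene (ipso participation of the arene) through a chair-like transition state in which the Z-configured C7=C8 bond already holds the arene over C11. The only new stereocentre, C10, is set by the catalyst-controlled face of bromine delivery; C6 is not yet stereogenic because the two dienone arms are identical. The step needs ipso rather than ortho attack, which ring size (six- against seven-membered) and the para-hydroxyl secure, and bromination of C10=C11 rather than of the ring or of C7=C8, which the low temperature, the twist of the styrenyl bond out of conjugation and its greater hindrance should favour.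

Step 6
Reactants: 9 (10S)-10-bromo-7,11,11-trimethylspiro[5.5]undeca-1,4,7-trien-3-one
Product: 11 (6R,10S)-10-bromo-7,11,11-trimethylspiro[5.5]undeca-1,7-dien-3-one, via silyl dienol ether 10 (not isolated)
Conditions: Cu(OAc)2 (5 mol %), DTBM-SEGPHOS (5.5 mol %; ligand enantiomer chosen for (6R,10S)-11), (EtO)2MeSiH (1.1 equiv), toluene, −40 → −20 °C; then 1 M HCl, THF, 0 °C
Reagents that add atoms: none
Why: Copper hydride catalysed asymmetric conjugate reduction is used as a desymmetrisation, in which the chiral bisphosphine–CuH should reduce only the C4=C5 arm (the one on the face of ring A opposite to the C10 bromide), which makes C6 stereogenic (6R), while the silyl dienol ether formed by σ-bond metathesis is inert to a second hydride until it is hydrolysed.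

Step 7
Reactants: 11 (6R,10S)-10-bromo-7,11,11-trimethylspiro[5.5]undeca-1,7-dien-3-one
Product: 13 (6R,10S)-10-bromo-7,11,11-trimethylspiro[5.5]undeca-2,7-dien-3-yl trifluoromethanesulfonate, via lithium enolate 12 (not isolated)
Conditions: L-Selectride (1.1 equiv), THF, −78 °C; then PhNTf2, −78 → 0 °C
Reagents that add atoms: N-phenylbis(trifluoromethanesulfonimide), O=S(=O)(N(c1ccccc1)S(=O)(=O)C(F)(F)F)C(F)(F)F
Why: 1,4-Reduction of the β-unsubstituted cyclohexenone by the bulky borohydride gives the C2=C3 lithium enolate regiospecifically, and kinetic O-triflation at low temperature freezes that position, so the configuration at C6 is carried into the alkenyl triflate.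

Step 8
Reactants: 13 (6R,10S)-10-bromo-7,11,11-trimethylspiro[5.5]undeca-2,7-dien-3-yl trifluoromethanesulfonate
Product: 14 (6R,10S)-10-bromo-3,7,11,11-tetramethylspiro[5.5]undeca-2,7-diene
Conditions: MeZnCl (2 equiv), Pd(PPh3)4 (5 mol %), THF, 40 °C
Reagents that add atoms: methylzinc chloride, C[Zn]Cl
Why: Negishi coupling of the alkenyl triflate with methylzinc chloride installs the C3 methyl group, and the hindered secondary alkyl bromide should not undergo oxidative addition to Pd(PPh3)4 under these conditions.

Step 9
Reactants: 14 (6R,10S)-10-bromo-3,7,11,11-tetramethylspiro[5.5]undeca-2,7-diene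
Product: 15 (2R,3R,6R,10S)-2,10-dibromo-3,7,11,11-tetramethylspiro[5.5]undec-7-en-3-ol
Conditions: NBS (1.05 equiv), acetone/H2O 4:1, 0 °C, dark
Reagents that add atoms: N-bromosuccinimide, O=C1CCC(=O)N1Br; water, O
Why: Bromohydrin formation on the less hindered ring-B alkene (C7=C8 is shielded by the spiro centre) proceeds by anti, Markovnikov opening of the bromonium ion by water at tertiary C3, which sets C2 and C3 trans, and Br+ is expected on the face of C2 cis to C11, away from the flatter C7 arm of ring A that should sit pseudo-axial with its methyl over the other face, giving the 2R,3R isomer whose chair carries Br, OH and C11 equatorial.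

**Compound list**

1 | but-2-yn-1-ol | CC#CCO | starting material
2 | sodium 2,2-bis(2-methoxyethoxy)-3-methyl-2,5-dihydro-1,2-oxaluminol-2-uide (five-membered O–Al–C alkenylalanate) | CC1=CCO[Al-]1(OCCOC)OCCOC.[Na+] | intermediate
3 | (2Z)-3-iodobut-2-en-1-ol | C/C(I)=C/CO | intermediate
4 | (2Z)-1-bromo-3-iodobut-2-ene | C/C(I)=C/CBr | intermediate
5 | (2-methylprop-1-en-1-yl)magnesium bromide | CC(C)=C[Mg]Br | starting material
6 | (2Z)-2-iodo-6-methylhepta-2,5-diene | C/C(I)=C/CC=C(C)C | intermediate
7 | (4-hydroxyphenyl)boronic acid | OB(O)c1ccc(O)cc1 | starting material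
8 | 4-[(2Z)-6-methylhepta-2,5-dien-2-yl]phenol | C/C(=C/CC=C(C)C)c1ccc(O)cc1 | intermediate
9 | (10S)-10-bromo-7,11,11-trimethylspiro[5.5]undeca-1,4,7-trien-3-one | CC1=CC[C@H](Br)C(C)(C)C12C=CC(=O)C=C2 | intermediate
10 | (6R,10S)-10-bromo-3-[diethoxy(methyl)silyloxy]-7,11,11-trimethylspiro[5.5]undeca-1,3,7-triene | CC1=CC[C@H](Br)C(C)(C)[C@@]12CC=C(O[Si](C)(OCC)OCC)C=C2 | intermediate
11 | (6R,10S)-10-bromo-7,11,11-trimethylspiro[5.5]undeca-1,7-dien-3-one | CC1=CC[C@H](Br)C(C)(C)[C@@]12CCC(=O)C=C2 | intermediate
12 | lithium (6R,10S)-10-bromo-7,11,11-trimethylspiro[5.5]undeca-2,7-dien-3-olate | CC1=CC[C@H](Br)C(C)(C)[C@@]12CCC(O[Li])=CC2 | intermediate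
13 | (6R,10S)-10-bromo-7,11,11-trimethylspiro[5.5]undeca-2,7-dien-3-yl trifluoromethanesulfonate | CC1=CC[C@H](Br)C(C)(C)[C@@]12CCC(OS(=O)(=O)C(F)(F)F)=CC2 | intermediate
14 | (6R,10S)-10-bromo-3,7,11,11-tetramethylspiro[5.5]undeca-2,7-diene | CC1=CC[C@H](Br)C(C)(C)[C@@]12CCC(C)=CC2 | intermediate
15 | (2R,3R,6R,10S)-2,10-dibromo-3,7,11,11-tetramethylspiro[5.5]undec-7-en-3-ol | CC1=CC[C@H](Br)C(C)(C)[C@@]12CC[C@@](C)(O)[C@H](Br)C2 | target

**Step count**

Total: 9 steps. Longest linear sequence: 9 steps (from but-2-yn-1-ol).

**Steps most likely to fail**

Step 5 (the proposed new method). Bromine may be delivered with poor face selectivity, or to the phenol ring or the styrenyl C7=C8 bond instead of C10=C11, before the ipso carbon can close. The fallback sets out from 6 and comes back at 9. It fixes the C10 configuration before the arene is attached and without a chiral bromine carrier. Shi epoxidation of the electron-rich C10=C11 bond of 6 (the iodo-alkene is deactivated) should give (3R)-3-[(2Z)-3-iodobut-2-en-1-yl]-2,2-dimethyloxirane F1. Suzuki–Miyaura coupling with 7 under the conditions of step 4 gives 4-{(2Z)-4-[(2R)-3,3-dimethyloxiran-2-yl]but-2-en-2-yl}phenol F2. Li2NiBr4 (THF, 0 °C) opens the epoxide at the secondary carbon with inversion to 4-[(2Z,5S)-5-bromo-6-hydroxy-6-methylhept-2-en-2-yl]phenol F3. Ionisation of the tertiary hydroxyl with BF3·OEt2 (CH2Cl2, −78 °C) regenerates, with bromine participation, the C10/C11 bromonium ion as one enantiomer, which the ipso carbon captures to give 9. The operations are of established type: asymmetric epoxidation, SN2 opening of an epoxide by bromide, cross-coupling, and enantiospecific generation of a bromonium ion from a β-bromo tertiary alcohol with capture by an arene. The last operation still closes the ring through the ipso carbon, so this fallback removes the dependence on catalytic bromine delivery but not on the ipso mode of closure.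

Step 6. The chiral copper hydride may fail to override the small intrinsic difference between the two enone double bonds, giving low selectivity at C6, or reduction may run on past the mono-ene stage. The fallback sets out from 9 and comes back at 12. Both enone double bonds are reduced with an achiral copper hydride catalyst (Cu(OAc)2, 1,2-bis(diphenylphosphino)benzene, PMHS, t-BuOH, toluene) to (10S)-10-bromo-7,11,11-trimethylspiro[5.5]undec-7-en-3-one F4, in which C6 is not stereogenic. A chiral lithium amide (the enantiomer of C2-symmetric lithium bis(1-phenylethyl)amide that furnishes 6R, LiCl, THF, −78 °C) then removes a proton from C2 in preference to C4 and gives the lithium enolate 12 directly, which is triflated as in step 7. C6 is thus set by group-selective deprotonation of a 4,4-disubstituted cyclohexanone instead of by conjugate reduction.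

Step 9. The bromonium ion may form on the wrong face of C2=C3, which would give the 2,3-bis-epimer, or on the ring-A alkene. The fallback sets out from 14 and comes back at 15. The electrophile is changed from bromine to oxygen, which reverses the facial requirement. Epoxidation with mCPBA (CH2Cl2, NaHCO3, 0 °C) on the ring-B face cis to C7 gives (2S,3R,6R,10S)-10-bromo-2,3-epoxy-3,7,11,11-tetramethylspiro[5.5]undec-7-ene F5. SN2 opening at the secondary carbon C2 with Li2NiBr4 (THF, 0 °C) then brings in bromide with inversion while the C3 oxygen stays, giving 15. The facial preference that would defeat step 9 is the one this sequence needs.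

**Further compounds**

F1 | step 5 | (3R)-3-[(2Z)-3-iodobut-2-en-1-yl]-2,2-dimethyloxirane | C/C(I)=C/C[C@H]1OC1(C)C
F2 | step 5 | 4-{(2Z)-4-[(2R)-3,3-dimethyloxiran-2-yl]but-2-en-2-yl}phenol | C/C(=C/C[C@H]1OC1(C)C)c1ccc(O)cc1
F3 | step 5 | 4-[(2Z,5S)-5-bromo-6-hydroxy-6-methylhept-2-en-2-yl]phenol | C/C(=C/C[C@H](Br)C(C)(C)O)c1ccc(O)cc1
F4 | step 6 | (10S)-10-bromo-7,11,11-trimethylspiro[5.5]undec-7-en-3-one | CC1=CC[C@H](Br)C(C)(C)C12CCC(=O)CC2
F5 | step 9 | (2S,3R,6R,10S)-10-bromo-2,3-epoxy-3,7,11,11-tetramethylspiro[5.5]undec-7-ene | CC1=CC[C@H](Br)C(C)(C)[C@@]12CC[C@@]3(C)O[C@H]3C2
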